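**Retrosynthetic overview**

- The last disconnection is the two benzyl ethers at O3 and O4', removed by neutral hydrogenolysis that leaves the C8 acetate alone.
- The strategy rests on ring A: its para oxygens at C5 (free OH) and C8 (OAc), with C6–H and C7–OMe between them, are the four carbons of methyl semisquarate. C4a=C8a is the C5=C6 bond of a 4-pyranone. Ring A is therefore cut at C5–C4a (6π electrocyclization of a dienylketene) and at C8–C8a (carbanion addition to a squarate carbonyl).
- The C8 oxygen is acetylated as a tertiary carbinol on the cyclobutenone, before ring A exists, so the ring A oxygens never need to be told apart on a polyphenol.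
- Ring C (3-benzyloxy-2-aryl-4-pyranone) comes from an aryl furyl carbinol by oxidative ring expansion, one further oxidation at C4 and dehydration.
- Order of rings: ring B is bought, ring C is made from the furan, ring A is closed last.

Key step: step 11

Assumption: a lithium amide is taken to deprotonate the 3-benzyloxy-2-aryl-4-pyranone at C6 (alpha to the ring oxygen), as it does at the corresponding carbon of chromones and 1-alkyl-4-pyridones. A magnesium amide is avoided because binding to the C4 carbonyl could steer metalation to C5.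

Step 1
Reactants: 1 furfural; 2 1-(benzyloxy)-4-bromobenzene
Product: 4 (4-(benzyloxy)phenyl)(furan-2-yl)methanol (racemic), via aryl Grignard reagent 3 (not isolated)
Conditions: 2, Mg turnings, I2 (cat.), THF, 40 °C; then 1, 0 °C; sat. aq NH4Cl
Reagents that add atoms: none
Why: Magnesium insertion into the aryl bromide and 1,2-addition of the aryl Grignard reagent to the aldehyde is a standard Grignard reaction; the carbinol center forms racemic, which does not matter because this carbon becomes sp2 C2 of ring C.

Step 2
Reactants: 4 (4-(benzyloxy)phenyl)(furan-2-yl)methanol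
Product: 5 2-(4-(benzyloxy)phenyl)-6-hydroxy-2H-pyran-3(6H)-one (racemic; both C6 epimers)
Conditions: N-bromosuccinimide (NBS), NaHCO3, THF/H2O (4:1), 0 °C
Reagents that add atoms: water, O
Why: Achmatowicz rearrangement: NBS oxidizes the electron-rich furan far faster than the benzyloxyarene, water opens the oxidized furan to a cis-enedione, and the carbinol oxygen closes onto the aldehyde to give the six-membered hemiacetal (the new acetal center is an epimer mixture of no consequence).

Step 3
Reactants: 5 2-(4-(benzyloxy)phenyl)-6-hydroxy-2H-pyran-3(6H)-one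
Product: 6 2-(4-(benzyloxy)phenyl)-6-methoxy-2H-pyran-3(6H)-one (racemic; both C6 epimers)
Conditions: HC(OMe)3, BF3·OEt2 (cat.), CH2Cl2, 0 °C
Reagents that add atoms: trimethyl orthoformate, COC(OC)OC
Why: Lewis acid catalysed glycosidation through the ring oxocarbenium ion turns the base-labile lactol into a methyl acetal that should withstand the alkaline peroxide of the next step.

Step 4
Reactants: 6 2-(4-(benzyloxy)phenyl)-6-methoxy-2H-pyran-3(6H)-one
Product: 7 4,5-epoxy-2-(4-(benzyloxy)phenyl)-6-methoxytetrahydro-2H-pyran-3-one (racemic diastereomer mixture)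
Conditions: 30% aq H2O2, NaOH (cat.), MeOH, 0 °C
Reagents that add atoms: hydrogen peroxide, OO
Why: Weitz–Scheffer nucleophilic epoxidation: hydroperoxide adds to C5 of the enone and the enolate closes the epoxide, which brings C4 to the oxidation level of the later pyranone carbonyl; all sp3 centers are destroyed in the next step, so the diastereomer mixture is acceptable.

Step 5
Reactants: 7 4,5-epoxy-2-(4-(benzyloxy)phenyl)-6-methoxytetrahydro-2H-pyran-3-one
Product: 8 2-(4-(benzyloxy)phenyl)-3-hydroxy-4H-pyran-4-one
Conditions: 2 M aq H2SO4, dioxane, 90 °C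
Reagents that add atoms: none
Why: Acid-catalysed isomerization of the α,β-epoxy ketone to the 3,4-dione, β-elimination of methanol and enolization toward the benzylic C2 should give the 3-hydroxy-4-pyranone, the same cascade by which maltol is made from its epoxy acetal.

Step 6
Reactants: 8 2-(4-(benzyloxy)phenyl)-3-hydroxy-4H-pyran-4-one
Product: 9 3-(benzyloxy)-2-(4-(benzyloxy)phenyl)-4H-pyran-4-one
Conditions: BnBr, K2CO3, DMF, 60 °C
Reagents that add atoms: benzyl bromide, BrCc1ccccc1
Why: Williamson etherification of the acidic enolic 3-OH, the only hydroxyl in the molecule, removes the last acidic proton before the metalation.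

Step 7
Reactants: 10 dimethyl squarate
Product: 11 4-hydroxy-2,3-dimethoxycyclobut-2-en-1-one (racemic)
Conditions: LiAlH(OtBu)3, THF, −78 → −20 °C; aq work-up
Reagents that add atoms: none
Why: One hydride from the bulky LiAlH(OtBu)3 adds 1,2 to one vinylogous ester carbonyl and the resulting alkoxide resists a second reduction at low temperature (carbinol center racemic, lost in step 8).

Step 8
Reactants: 11 4-hydroxy-2,3-dimethoxycyclobut-2-en-1-one
Product: 12 3-methoxycyclobut-3-ene-1,2-dione (methyl semisquarate)
Conditions: conc. aq HCl (cat.), CH2Cl2, rt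
Reagents that add atoms: none
Why: Acid-promoted vinylogous elimination of methanol with allylic transposition converts the hydroxy enone into the cyclobutenedione, as in the standard preparation of alkyl semisquarates.

Step 9
Reactants: 9 3-(benzyloxy)-2-(4-(benzyloxy)phenyl)-4H-pyran-4-one; 12 3-methoxycyclobut-3-ene-1,2-dione
Product: 14 3-(benzyloxy)-2-(4-(benzyloxy)phenyl)-6-(1-hydroxy-2-methoxy-4-oxocyclobut-2-en-1-yl)-4H-pyran-4-one (racemic), via 6-lithiopyranone 13 (not isolated)
Conditions: lithium 2,2,6,6-tetramethylpiperidide (LiTMP, from 2,2,6,6-tetramethylpiperidine and n-BuLi), THF, −78 °C, 9 added to the base; then 12, −78 °C; sat. aq NH4Cl at −78 °C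
Reagents that add atoms: none
Why: Proposed new method: LiTMP should remove the C6 hydrogen of 9, the kinetically most acidic sp2 C–H because it is alpha to ring oxygen O1 and beta to the C4 carbonyl, and a lithium amide follows this intrinsic acidity where a carbonyl-bound magnesium amide might go to C5; the vinyllithium 13 then adds 1,2 to the ketone-like carbonyl of 12 (the one attached to C–OMe), which is much more electrophilic than the vinylogous ester carbonyl, so that the future C8–C8a bond forms with OMe, H and the remaining carbonyl already in the order ring A requires (new carbinol center racemic and later destroyed); the closest known reaction types are the lithium amide lithiation of chromones, 1-alkyl-4-pyridones and uracils at the carbon alpha to the ring heteroatom and the 1,2-addition of organolithium reagents to squarate and semisquarate esters.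

Step 10
Reactants: 14 3-(benzyloxy)-2-(4-(benzyloxy)phenyl)-6-(1-hydroxy-2-methoxy-4-oxocyclobut-2-en-1-yl)-4H-pyran-4-one
Product: 15 1-[5-(benzyloxy)-6-(4-(benzyloxy)phenyl)-4-oxo-4H-pyran-2-yl]-2-methoxy-4-oxocyclobut-2-en-1-yl acetate (racemic)
Conditions: Ac2O, Et3N, DMAP (cat.), CH2Cl2, 0 °C
Reagents that add atoms: acetic anhydride, CC(=O)OC(C)=O
Why: DMAP-catalysed acylation (Steglich type) through the N-acetylpyridinium ion is reactive enough for the hindered tertiary carbinol, and the low temperature and weak base should leave the cyclobutenone ring closed.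

Step 11
Reactants: 15 1-[5-(benzyloxy)-6-(4-(benzyloxy)phenyl)-4-oxo-4H-pyran-2-yl]-2-methoxy-4-oxocyclobut-2-en-1-yl acetate
Product: 18 3-(benzyloxy)-2-(4-(benzyloxy)phenyl)-5-hydroxy-7-methoxy-4-oxo-4H-chromen-8-yl acetate (3,4'-di-O-benzylpollenitin 8-acetate), via dienylketene 16 (not isolated), via cyclohexadienone 17 (not isolated)
Conditions: degassed toluene (0.02 M), 110 °C, Ar
Reagents that add atoms: none
Why: Proposed new method: on heating, the cyclobutenone C1–C4 bond of 15 should open by thermal conrotatory 4π electrocyclic ring opening to the (Z)-dienylketene 16, whose ketene carbon then bonds to pyranone C5 in a thermal disrotatory 6π electrocyclization (the new C5–C4a bond of the flavone), and dienone 17 enolizes at once because its C4a–H lies between two carbonyl groups, giving the phenol whose C5–OH is hydrogen-bonded to the C4 carbonyl. The closest known reaction type is the Moore–Liebeskind thermal rearrangement of 4-aryl- and 4-alkenyl-4-hydroxy (or 4-silyloxy, 4-alkoxy) cyclobutenones to hydroquinones and their monoethers; not yet shown are a 4-pyranone C5=C6 bond as the third π component and an acetate as the oxygen substituent at C4. Ring A is the only ring closed, as a six-membered carbocycle by 6π electrocyclization onto the C5=C6 bond of ring C, an enol-ether-like alkene with its nucleophilic end at C5 and so little aromatic stabilization that closure should cost hardly more than with a simple alkenyl group. The only new stereocenter is the transient C4a of 17, formed racemic and erased by tautomerization, so 18 is achiral. The step needs the acetoxy group to rotate outward and the pyranonyl group inward during ring opening, and this torquoselectivity is secured by the lone-pair donor character of the C4 oxygen (outward preference) against the acceptor-like pyranon-6-yl group (content to turn inward). The placement of C5–OH, C6–H, C7–OMe and C8–OAc needs no further control because it is fixed by the constitution of 15, and the acetate cannot migrate since its only neighbours are the C7 methyl ether and ring oxygen O1.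

Step 12
Reactants: 18 3-(benzyloxy)-2-(4-(benzyloxy)phenyl)-5-hydroxy-7-methoxy-4-oxo-4H-chromen-8-yl acetate
Product: 19 3,5-dihydroxy-2-(4-hydroxyphenyl)-7-methoxy-4-oxo-4H-chromen-8-yl acetate (pollenitin 8-acetate)
Conditions: H2 (1 atm), 10% Pd/C, EtOAc/THF, rt
Reagents that add atoms: none
Why: Palladium-catalysed hydrogenolysis cleaves both benzyl C–O bonds under neutral, non-nucleophilic conditions that should spare the aryl acetate, the aryl methyl ether and the C2=C3 bond of the flavonol.

**Compound list**

1 | furfural | O=Cc1ccco1 | starting material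
2 | 1-(benzyloxy)-4-bromobenzene | Brc1ccc(OCc2ccccc2)cc1 | starting material
3 | (4-(benzyloxy)phenyl)magnesium bromide | Br[Mg]c1ccc(OCc2ccccc2)cc1 | intermediate
4 | (4-(benzyloxy)phenyl)(furan-2-yl)methanol (racemic) | OC(c1ccco1)c1ccc(OCc2ccccc2)cc1 | intermediate
5 | 2-(4-(benzyloxy)phenyl)-6-hydroxy-2H-pyran-3(6H)-one (racemic, epimer mixture) | OC1C=CC(=O)C(c2ccc(OCc3ccccc3)cc2)O1 | intermediate
6 | 2-(4-(benzyloxy)phenyl)-6-methoxy-2H-pyran-3(6H)-one (racemic, epimer mixture) | COC1C=CC(=O)C(c2ccc(OCc3ccccc3)cc2)O1 | intermediate
7 | 4,5-epoxy-2-(4-(benzyloxy)phenyl)-6-methoxytetrahydro-2H-pyran-3-one (racemic, diastereomer mixture) | COC1OC(c2ccc(OCc3ccccc3)cc2)C(=O)C2OC21 | intermediate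
8 | 2-(4-(benzyloxy)phenyl)-3-hydroxy-4H-pyran-4-one | O=c1ccoc(-c2ccc(OCc3ccccc3)cc2)c1O | intermediate
9 | 3-(benzyloxy)-2-(4-(benzyloxy)phenyl)-4H-pyran-4-one | O=c1ccoc(-c2ccc(OCc3ccccc3)cc2)c1OCc1ccccc1 | intermediate
10 | dimethyl squarate (3,4-dimethoxycyclobut-3-ene-1,2-dione) | COC1=C(OC)C(=O)C1=O | starting material
11 | 4-hydroxy-2,3-dimethoxycyclobut-2-en-1-one (racemic) | COC1=C(OC)C(O)C1=O | intermediate
12 | 3-methoxycyclobut-3-ene-1,2-dione (methyl semisquarate) | COC1=CC(=O)C1=O | intermediate
13 | 3-(benzyloxy)-2-(4-(benzyloxy)phenyl)-6-lithio-4H-pyran-4-one | [Li]c1cc(=O)c(OCc2ccccc2)c(-c2ccc(OCc3ccccc3)cc2)o1 | intermediate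
14 | 3-(benzyloxy)-2-(4-(benzyloxy)phenyl)-6-(1-hydroxy-2-methoxy-4-oxocyclobut-2-en-1-yl)-4H-pyran-4-one (racemic) | COC1=CC(=O)C1(O)c1cc(=O)c(OCc2ccccc2)c(-c2ccc(OCc3ccccc3)cc2)o1 | intermediate
15 | 1-[5-(benzyloxy)-6-(4-(benzyloxy)phenyl)-4-oxo-4H-pyran-2-yl]-2-methoxy-4-oxocyclobut-2-en-1-yl acetate (racemic) | COC1=CC(=O)C1(OC(C)=O)c1cc(=O)c(OCc2ccccc2)c(-c2ccc(OCc3ccccc3)cc2)o1 | intermediate
16 | (Z)-dienylketene: (Z)-1-[5-(benzyloxy)-6-(4-(benzyloxy)phenyl)-4-oxo-4H-pyran-2-yl]-2-methoxy-4-oxobuta-1,3-dien-1-yl acetate, ketenyl and pyranonyl groups cis | O=C=C/C(OC)=C(/OC(C)=O)c1cc(=O)c(OCc2ccccc2)c(-c2ccc(OCc3ccccc3)cc2)o1 | intermediate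
17 | 3-(benzyloxy)-2-(4-(benzyloxy)phenyl)-7-methoxy-4,5-dioxo-4a,5-dihydro-4H-chromen-8-yl acetate (racemic 4a-H dienone) | COC1=CC(=O)C2C(=O)C(OCc3ccccc3)=C(c3ccc(OCc4ccccc4)cc3)OC2=C1OC(C)=O | intermediate
18 | 3-(benzyloxy)-2-(4-(benzyloxy)phenyl)-5-hydroxy-7-methoxy-4-oxo-4H-chromen-8-yl acetate (3,4'-di-O-benzylpollenitin 8-acetate) | COc1cc(O)c2c(=O)c(OCc3ccccc3)c(-c3ccc(OCc4ccccc4)cc3)oc2c1OC(C)=O | intermediate
19 | 3,5-dihydroxy-2-(4-hydroxyphenyl)-7-methoxy-4-oxo-4H-chromen-8-yl acetate (pollenitin 8-acetate) | COc1cc(O)c2c(=O)c(O)c(-c3ccc(O)cc3)oc2c1OC(C)=O | target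

**Step count and risks**

Total step count: 12. Longest linear sequence: 10 steps (steps 1–6 and 9–12); the squarate branch (steps 7–8) joins at step 9.

Steps most likely to fail:

1. Step 9 (labelled). The lithiated pyranone may add in conjugate fashion to pyranone not yet metalated, deprotonation may occur at C5 with ring opening, or residual amide may attack the semisquarate. The fallback sets out from 9 and comes back at 14, using known reaction types (in situ trapping metalation, iodolysis of an organozinc, halogen–magnesium exchange, Grignard addition to a squarate-type dione). Compound 9 would be lithiated with LiTMP in the presence of ZnCl2·2LiCl at −78 °C, so that each lithiated molecule is trapped at once as the unreactive [5-(benzyloxy)-6-(4-(benzyloxy)phenyl)-4-oxo-4H-pyran-2-yl]zinc chloride F1. Iodolysis with I2 in THF should give 3-(benzyloxy)-2-(4-(benzyloxy)phenyl)-6-iodo-4H-pyran-4-one F2, which can be purified and its regiochemistry checked. Iodine–magnesium exchange with iPrMgCl·LiCl at −78 °C, with no amide base and no unmetalated pyranone present, should then give [5-(benzyloxy)-6-(4-(benzyloxy)phenyl)-4-oxo-4H-pyran-2-yl]magnesium chloride F3, which is added to 12 at −78 °C to give 14 after NH4Cl work-up.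

2. Step 11 (labelled). The acetate may fail to direct the ring opening outward, or the ketene may be consumed by dimerization or acyl transfer before the 6π closure. The fallback sets out from 14 and comes back at 18, using the rearrangement in its documented form with a free C4 hydroxyl. Heating 14 in degassed toluene or p-xylene under argon should give the hydroquinone 3-(benzyloxy)-2-(4-(benzyloxy)phenyl)-5,8-dihydroxy-7-methoxy-4H-chromen-4-one F4. One equivalent of Ac2O in pyridine/CH2Cl2 at 0 °C should then acetylate only the C8 hydroxyl, because the C5 hydroxyl is held in a hydrogen bond to the C4 carbonyl, giving 18.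

3. Step 5. The epoxy acetal may fragment or ring-contract under acid instead of forming the dione, and a benzyl ether may be lost. The fallback sets out from 2 (through its Grignard reagent 3) and comes back at 9, replacing the furan-based construction of ring C by a cross-coupling.
   - Reagent 3 would be borylated with B(OMe)3 and worked up with dilute acid to give (4-(benzyloxy)phenyl)boronic acid F5.
   - Commercial 3-hydroxy-4H-pyran-4-one (pyromeconic acid, O=c1ccocc1O) would be brominated with NBS at C2, the position ortho to its enolic hydroxyl, to give 2-bromo-3-hydroxy-4H-pyran-4-one F6.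
   - F6 would be benzylated (BnBr, K2CO3, DMF) to 3-(benzyloxy)-2-bromo-4H-pyran-4-one F7.
   - Suzuki–Miyaura coupling of F5 and F7 (Pd(PPh3)4, K2CO3, dioxane/H2O, 90 °C) should give 9.

**Further compounds**

F1 | step 9 | [5-(benzyloxy)-6-(4-(benzyloxy)phenyl)-4-oxo-4H-pyran-2-yl]zinc chloride | Cl[Zn]c1cc(=O)c(OCc2ccccc2)c(-c2ccc(OCc3ccccc3)cc2)o1
F2 | step 9 | 3-(benzyloxy)-2-(4-(benzyloxy)phenyl)-6-iodo-4H-pyran-4-one | Ic1cc(=O)c(OCc2ccccc2)c(-c2ccc(OCc3ccccc3)cc2)o1
F3 | step 9 | [5-(benzyloxy)-6-(4-(benzyloxy)phenyl)-4-oxo-4H-pyran-2-yl]magnesium chloride | Cl[Mg]c1cc(=O)c(OCc2ccccc2)c(-c2ccc(OCc3ccccc3)cc2)o1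
F4 | step 11 | 3-(benzyloxy)-2-(4-(benzyloxy)phenyl)-5,8-dihydroxy-7-methoxy-4H-chromen-4-one | COc1cc(O)c2c(=O)c(OCc3ccccc3)c(-c3ccc(OCc4ccccc4)cc3)oc2c1O
F5 | step 5 | (4-(benzyloxy)phenyl)boronic acid | OB(O)c1ccc(OCc2ccccc2)cc1
F6 | step 5 | 2-bromo-3-hydroxy-4H-pyran-4-one | O=c1ccoc(Br)c1O
F7 | step 5 | 3-(benzyloxy)-2-bromo-4H-pyran-4-one | O=c1ccoc(Br)c1OCc1ccccc1
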